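## Retrosynthetic overview

- The target comes from Cl→Br exchange at the primary allylic carbon of a trichloride, which comes from double-inversion chlorination of an all-cis bromo triol.
- The triol comes from oxidative dearomatisation of a 2,3-fused furan with singlet oxygen and hydride reduction in the same flask. The furan ring is the latent (Z)-O–C–C=C–C–O unit, so its opening gives the exocyclic alkene geometry and both allylic oxygens (key step).
- The furan alcohol comes from CBS reduction of a 6,7-dihydrobenzofuran-4(5H)-one, made by intramolecular Friedel–Crafts acylation at furan C-3 (the only carbocycle-forming step).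
- The acid for that acylation comes from tert-alkylation of furan at C-2 by a β-bromo-γ-lactone opened with Me3SiOTf (the acid passes through its silyl ester). The lactone is made by asymmetric bromolactonisation of 4-methylpent-3-enoic acid, which sets the C–Br centre.
- Ring order: γ-lactone (temporary, opened in the next step), then the cyclohexane ring (closed onto the purchased furan ring), then the furan ring is opened.

The bromolactonisation catalyst is chosen from the pseudo-enantiomeric hydroquinine and hydroquinidine 1,4-phthalazinediyl diethers so that the (4S)-lactone is formed.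

## Route

Step 1
Reactants: 1 4-methylpent-3-enoic acid
Product: 2 (4S)-4-bromo-5,5-dimethyloxolan-2-one
Conditions: NBS, hydroquinine or hydroquinidine 1,4-phthalazinediyl diether (cat., the appropriate one for the (4S)-lactone), CHCl3/hexane 1:1, −40 °C
Reagents that add atoms: N-bromosuccinimide, O=C1CCC(=O)N1Br
Why: Catalytic asymmetric bromolactonisation (5-endo halolactonisation): the alkaloid catalyst delivers Br+ to one face of the trisubstituted alkene and the carboxylate opens the bromonium ion at the tertiary carbon (Markovnikov), which sets the C–Br stereocentre as S and places the future gem-dimethyl carbon on the lactone oxygen.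

Step 2
Reactants: 2 (4S)-4-bromo-5,5-dimethyloxolan-2-one; 3 furan
Product: 5 (3S)-3-bromo-4-(furan-2-yl)-4-methylpentanoic acid, via silyl ester 4 (not isolated)
Conditions: Me3SiOTf, 2,6-di-tert-butyl-4-methylpyridine, CH2Cl2/furan 4:1, −40 to 0 °C; then aq. NaH2PO4
Reagents that add atoms: none
Why: Proposed new method: Me3SiOTf silylates the lactone carbonyl and the tertiary alkyl–oxygen bond then ionises, as in the Me3SiOTf cleavage of tert-butyl esters to silyl esters, with anchimeric help from the vicinal bromine; the bromonium/tertiary cation is captured at its tertiary carbon by C-2 of furan (Friedel–Crafts alkylation), the hindered pyridine takes up the released proton so that no free strong acid meets the furan, and the carboxylate stays capped as silyl ester 4 until the aqueous work-up frees acid 5; the CHBr carbon never becomes a cationic centre, so its configuration is kept; the closest known reactions are Friedel–Crafts alkylation of arenes with γ,γ-dimethylbutyrolactone, tert-alkylation of furan, and arene capture of bromonium ions in halonium-induced polyene cyclisations.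

Step 3
Reactants: 5 (3S)-3-bromo-4-(furan-2-yl)-4-methylpentanoic acid
Product: 7 (6S)-6-bromo-7,7-dimethyl-6,7-dihydro-1-benzofuran-4(5H)-one, via acid chloride 6 (not isolated)
Conditions: (COCl)2, CH2Cl2, rt; then SnCl4, CH2Cl2 (high dilution), −78 °C
Reagents that add atoms: none
Why: Intramolecular Friedel–Crafts acylation: the acylium ion from acid chloride 6 can reach only C-3 of the 2-alkylfuran, so the six-membered ketone forms (gem-dimethyl effect, high dilution against intermolecular attack at the free α-position) and the C–Br centre is not involved.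

Step 4
Reactants: 7 (6S)-6-bromo-7,7-dimethyl-6,7-dihydro-1-benzofuran-4(5H)-one
Product: 8 (4R,6S)-6-bromo-7,7-dimethyl-4,5,6,7-tetrahydro-1-benzofuran-4-ol
Conditions: (S)-1-methyl-3,3-diphenyltetrahydro-1H,3H-pyrrolo[1,2-c][1,3,2]oxazaborole (cat.), BH3·SMe2, THF, −20 °C; MeOH quench
Reagents that add atoms: none
Why: Corey–Bakshi–Shibata reduction of a heteroaryl ketone under non-basic conditions (no E1cB loss of HBr): with furyl as the large group the (S)-catalyst gives the (4R)-carbinol, which is also the cis product (OH cis to Br) of axial hydride attack on the substrate, so catalyst and substrate control are matched.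

Step 5
Reactants: 8 (4R,6S)-6-bromo-7,7-dimethyl-4,5,6,7-tetrahydro-1-benzofuran-4-ol
Product: 11 (1R,2Z,3R,5S)-5-bromo-2-(2-hydroxyethylidene)-4,4-dimethylcyclohexane-1,3-diol, via furan endoperoxide 9 (not isolated), via Z-keto-enal 10 (not isolated)
Conditions: O2, 5,10,15,20-tetraphenylporphyrin (cat.), visible light, CH2Cl2, −78 °C; Me2S, −78 °C; then MeOH, CeCl3·7H2O, NaBH4, −78 to −20 °C
Reagents that add atoms: dioxygen, O=O
Why: Dearomatising [4+2] photooxygenation of the furan gives endoperoxide 9, Me2S reduces its O–O bond to the (Z)-4-oxo-enal 10 whose Z geometry is inherited from the ring, and Luche 1,2-reduction then reduces aldehyde and ketone, hydride attacking the ring carbonyl axially, anti to the axial methyl of the neighbouring quaternary carbon (as in 4,4-dimethyl-3-keto steroids), to give the equatorial alcohol cis to Br and to the first OH.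

Step 6
Reactants: 11 (1R,2Z,3R,5S)-5-bromo-2-(2-hydroxyethylidene)-4,4-dimethylcyclohexane-1,3-diol
Product: 12 (1S,3S,4Z,5S)-1-bromo-3,5-dichloro-4-(2-chloroethylidene)-2,2-dimethylcyclohexane
Conditions: PPh3, Cl3CC(O)CCl3, CH2Cl2, −30 to 0 °C
Reagents that add atoms: hexachloroacetone, ClC(Cl)(Cl)C(=O)C(Cl)(Cl)Cl
Why: Appel-type chlorination with PPh3/hexachloroacetone: each alkoxyphosphonium is displaced by chloride in an SN2 reaction without allylic transposition, so both secondary allylic carbinols are inverted (both Cl end up trans to Br and cis to each other) and the primary alcohol becomes the primary chloride.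

Step 7
Reactants: 12 (1S,3S,4Z,5S)-1-bromo-3,5-dichloro-4-(2-chloroethylidene)-2,2-dimethylcyclohexane
Product: 13 (1S,3S,4Z,5S)-1-bromo-4-(2-bromoethylidene)-3,5-dichloro-2,2-dimethylcyclohexane
Conditions: LiBr (excess), acetone, 0 °C to rt
Reagents that add atoms: lithium bromide, [Li+].[Br-]
Why: Finkelstein halide exchange (SN2): bromide displaces only the unhindered primary allylic chloride, the two secondary chlorides (one of them neopentyl) reacting far more slowly, and the excess of LiBr together with the low solubility of LiCl in acetone drives the exchange without touching any stereocentre.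

## Compound list

1 | 4-methylpent-3-enoic acid | CC(C)=CCC(=O)O | starting material
2 | (4S)-4-bromo-5,5-dimethyloxolan-2-one | CC1(C)OC(=O)C[C@@H]1Br | intermediate
3 | furan | c1ccoc1 | starting material
4 | trimethylsilyl (3S)-3-bromo-4-(furan-2-yl)-4-methylpentanoate | C[Si](C)(C)OC(=O)C[C@H](Br)C(C)(C)c1ccco1 | intermediate
5 | (3S)-3-bromo-4-(furan-2-yl)-4-methylpentanoic acid | OC(=O)C[C@H](Br)C(C)(C)c1ccco1 | intermediate
6 | (3S)-3-bromo-4-(furan-2-yl)-4-methylpentanoyl chloride | O=C(Cl)C[C@H](Br)C(C)(C)c1ccco1 | intermediate
7 | (6S)-6-bromo-7,7-dimethyl-6,7-dihydro-1-benzofuran-4(5H)-one | CC1(C)[C@@H](Br)CC(=O)c2ccoc21 | intermediate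
8 | (4R,6S)-6-bromo-7,7-dimethyl-4,5,6,7-tetrahydro-1-benzofuran-4-ol | CC1(C)[C@@H](Br)C[C@@H](O)c2ccoc21 | intermediate
9 | (4R,6S)-6-bromo-7,7-dimethyl-4,5,6,7-tetrahydro-2H-2,7a-epidioxy-1-benzofuran-4-ol (furan endoperoxide, both facial adducts) | CC1(C)[C@@H](Br)C[C@@H](O)C2=CC3OOC12O3 | intermediate
10 | (2Z)-2-[(4S,6R)-4-bromo-6-hydroxy-3,3-dimethyl-2-oxocyclohexylidene]acetaldehyde | CC1(C)[C@@H](Br)C[C@@H](O)/C(=C/C=O)C1=O | intermediate
11 | (1R,2Z,3R,5S)-5-bromo-2-(2-hydroxyethylidene)-4,4-dimethylcyclohexane-1,3-diol | CC1(C)[C@@H](Br)C[C@@H](O)/C(=C/CO)[C@H]1O | intermediate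
12 | (1S,3S,4Z,5S)-1-bromo-3,5-dichloro-4-(2-chloroethylidene)-2,2-dimethylcyclohexane | CC1(C)[C@@H](Br)C[C@H](Cl)/C(=C/CCl)[C@@H]1Cl | intermediate
13 | (1S,3S,4Z,5S)-1-bromo-4-(2-bromoethylidene)-3,5-dichloro-2,2-dimethylcyclohexane | CC1(C)[C@@H](Br)C[C@H](Cl)/C(=C/CBr)[C@@H]1Cl | target

## Step count and risks

Total steps: 7. Longest linear sequence: 7 steps (1 to 13); furan 3 enters in step 2.

**Step 2 (most likely to fail).** The lactone may not ionise, the cation may lose a proton to give an allylic bromide, or furan may take Br+ from the bromonium ion instead of forming the C–C bond. The fallback sets out from 1 and 3 and comes back to the route at 8; it builds the carbocycle first and brings in bromine afterwards. Bi(OTf)3-catalysed hydroarylation of 3 with 1 in (CF3)2CHOH gives 4-(furan-2-yl)-4-methylpentanoic acid F1. Ring closure in P2O5/MeSO3H gives 7,7-dimethyl-6,7-dihydro-1-benzofuran-4(5H)-one F2. Dehydrogenation with 2-iodoxybenzoic acid gives 7,7-dimethyl-1-benzofuran-4(7H)-one F3. Conjugate addition of HBr (Me3SiBr at −40 °C, then mild hydrolysis) gives rac-6-bromo-7,7-dimethyl-6,7-dihydro-1-benzofuran-4(5H)-one F4. Reduction of the racemate with the catalyst of step 4 is catalyst-controlled at the carbinol and gives 8 together with (4R,6R)-6-bromo-7,7-dimethyl-4,5,6,7-tetrahydro-1-benzofuran-4-ol F5, separated by chromatography. The C–Br centre is thus resolved through the carbinol, at the cost of half the material.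

**Step 5.** The Z-keto-enal 10 may isomerise to the E form before it is reduced, a half-reduced hydroxy-carbonyl intermediate may close to a lactol and lose water back to a furan, or the hindered ketone may be reduced with poor facial control. The fallback sets out from 8 and comes back to the route at 11; it locks the alkene geometry in a lactone ring. Photooxygenation of 8 in the presence of i-Pr2NEt fragments endoperoxide 9 to (4R,6S)-6-bromo-4,7a-dihydroxy-7,7-dimethyl-5,6,7,7a-tetrahydro-1-benzofuran-2(4H)-one F6. NaBH4 reduces the ring-opened keto acid, which relactonises to (4R,6S,7aR)-6-bromo-4-hydroxy-7,7-dimethyl-5,6,7,7a-tetrahydro-1-benzofuran-2(4H)-one F7. Excess i-Bu2AlH (−78 to 0 °C) then reduces the lactone to 11.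

**Step 6.** The Z-1,4-diol may close to a dihydrofuran, and the neopentyl allylic carbinol may react with allylic transposition or not at all. The fallback sets out from 11 and comes back to the route at 12; it uses the ether closure and an SN1-type opening instead of SN2 at the hindered carbon. Intramolecular Mitsunobu etherification (PPh3, diisopropyl azodicarboxylate) gives (4R,6S,7aR)-6-bromo-7,7-dimethyl-2,4,5,6,7,7a-hexahydro-1-benzofuran-4-ol F8; the primary carbon is the electrophile, so the ring carbon keeps its configuration. BCl3 at −78 °C ionises the allylic ring C–O bond and chloride adds axially, anti to the axial methyl, to give (1R,2Z,3S,5S)-5-bromo-3-chloro-2-(2-hydroxyethylidene)-4,4-dimethylcyclohexan-1-ol F9, whose two remaining hydroxyls cannot cyclise. PPh3/hexachloroacetone then gives 12, with inversion needed only at the unhindered carbinol.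

Further compounds

F1 | step 2 | 4-(furan-2-yl)-4-methylpentanoic acid | OC(=O)CCC(C)(C)c1ccco1
F2 | step 2 | 7,7-dimethyl-6,7-dihydro-1-benzofuran-4(5H)-one | CC1(C)CCC(=O)c2ccoc21
F3 | step 2 | 7,7-dimethyl-1-benzofuran-4(7H)-one | CC1(C)C=CC(=O)c2ccoc21
F4 | step 2 | rac-6-bromo-7,7-dimethyl-6,7-dihydro-1-benzofuran-4(5H)-one | CC1(C)C(Br)CC(=O)c2ccoc21
F5 | step 2 | (4R,6R)-6-bromo-7,7-dimethyl-4,5,6,7-tetrahydro-1-benzofuran-4-ol | CC1(C)[C@H](Br)C[C@@H](O)c2ccoc21
F6 | step 5 | (4R,6S)-6-bromo-4,7a-dihydroxy-7,7-dimethyl-5,6,7,7a-tetrahydro-1-benzofuran-2(4H)-one (both 7a-epimers) | CC1(C)[C@@H](Br)C[C@@H](O)C2=CC(=O)OC12O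
F7 | step 5 | (4R,6S,7aR)-6-bromo-4-hydroxy-7,7-dimethyl-5,6,7,7a-tetrahydro-1-benzofuran-2(4H)-one | CC1(C)[C@@H](Br)C[C@@H](O)C2=CC(=O)O[C@@H]12
F8 | step 6 | (4R,6S,7aR)-6-bromo-7,7-dimethyl-2,4,5,6,7,7a-hexahydro-1-benzofuran-4-ol | CC1(C)[C@@H](Br)C[C@@H](O)C2=CCO[C@@H]12
F9 | step 6 | (1R,2Z,3S,5S)-5-bromo-3-chloro-2-(2-hydroxyethylidene)-4,4-dimethylcyclohexan-1-ol | CC1(C)[C@@H](Br)C[C@@H](O)/C(=C/CO)[C@@H]1Cl
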